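## Structural features

Komaroviquinone is an icetexane: cyclohexane ring A (C1–C5 and C10, gem-dimethyl at C4) shares the C5–C10 bond with the seven-membered carbocycle ring B (C5, C6, C7, C8, C9, C20, C10), and ring B shares C8–C9 with the fully substituted methoxy-p-quinone ring C (carbonyls C11 and C14, methoxy on C12, isopropyl on C13). An oxygen atom spans C7 and C10, so that O, C7, C6, C5 and C10 form a tetrahydrofuran inside an 8-oxabicyclo[3.2.1]octane, and C7 is a tertiary hemiketal carbon at a bridgehead. The three stereocenters are neighbours: C5, the only one bearing hydrogen, is bonded to the oxygenated quaternary C10, and C7 lies across the one-atom bridge; because the tetrahydrofuran can only be cis-fused to ring A without prohibitive strain and C7 is a bridgehead, C10 and C7 follow from C5. The fragile parts are the hemiketal (ring–chain tautomerism, acid-labile tertiary C10–O bond) and the quinone (nucleophiles, bases, reductants), so the quinone is best carried as an 11,12,14-trimethoxyarene until the last step. The real difficulty is the enantioselective construction of ring B together with C5, which is wedged between the quaternary carbons C4 and C10 and has no functional handle of its own. The key step uses the fact that C7(=O)–C6H2–C5–C10, with a heteroatom on C10, is the retron of a γ,δ-unsaturated ketone C7(=O)–C6–C5–C10=C1: a [3,3] shift of an allyl vinyl ether with its oxygen on C1 forms C5–C6, delivers the C7 ketone and leaves C1=C10 to accept the bridging oxygen. A check of the descriptors shows that (R) at C1 of the rearrangement substrate correlates with (S) at C5 of its product and with (5S,7S,10S) in the target, so the key-step structures are consistent and need no correction.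

## Logic of the disconnections

18 ⇒ 16 (through 17). No skeletal bond is cut: the C11 and C14 carbonyls are traced back to aryl methyl ethers and the C7 hydroxyl to a methoxy group. This hides the quinone and locks the hemiketal, so every earlier step handles a robust hexasubstituted arene. The forward operation must hydrolyse a bridged ketal and then remove only the para pair of methyl groups. Hydrolysis is placed first, at the stage of 17, while the arene is still electron-rich enough to stabilise the ring-opened oxocarbenium ion.

16 ⇒ 14 (through 15). The C10–O bond of the bridge is cut, with a C1–I bond as the trace of an electrophilic cyclisation. This removes the bicyclic ketal and two stereocenters (C10, C7) at once and leaves a γ,δ-unsaturated ketone with one stereocenter. The forward step needs the electrophile on the α face of C1=C10 and Markovnikov, 5-exo attack of the C7 oxygen on C10. The tether through C6 permits only the cis-fused tetrahydrofuran.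

14 ⇒ 13. C5–C6 is cut and O–C1 is rejoined. The cut is placed here because it turns the most hindered C–C bond (beside C4) and the C5 stereocenter into a C–O bond at a secondary allylic carbinol, which is easy to set. Ring B becomes a seven-membered oxacycle. The forward step must be a concerted suprafacial shift through a boat-shaped transition state, without ionisation of C1–O.

13 ⇒ 12. The C6=C7 bond is cut back to a lactone carbonyl. The labile enol ether is thus made in one step from a stable lactone. The forward step needs a non-acidic methylenating agent that accepts a di-ortho-substituted aryl lactone.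

12 ⇒ 11 ⇒ 10. First the acyl C7–O bond is cut, then C7–C8 (carboxyl from an aryl bromide). Cutting the acyl–oxygen and not the alkyl–oxygen bond leaves C1 untouched, so its configuration is retained. Carrying C7 as bromine up to 10, not as an ester, avoids saponifying a hindered benzoate and shortens the arene synthesis. The forward steps need bromine–lithium exchange in the presence of an alkoxide and activation of a hindered acid.

10 ⇒ 9. The C1–H bond is cut (carbinol back to the enone carbonyl). This is the only reagent-controlled stereochemical step, and it is placed on a 2-substituted cyclohexenone, a substrate class well suited to oxazaborolidine reduction. The demand is clean 1,2-selectivity and high facial selectivity.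

9 ⇒ 5 + 7. The C20–C10 bond between benzylic and vinylic carbon is cut. This splits the molecule into two fragments of similar size. The forward step needs zinc insertion into C–Cl and palladium insertion into C–I, with the aryl C–Br bond left alone in both.

7 ⇒ 6. The C10–I bond is cut; the forward α-iodination of the enone is a one-step operation on a commercial material.

5 ⇒ 4 ⇒ 3 ⇒ 2 ⇒ 1. C9–C20 (chloromethylation), C8–Br (bromination), then the C13–isopropyl bond (addition of an aryllithium to a ketone, followed by C–O reduction) are cut in turn. Each substituent enters at the position the existing groups direct to; the last ring position is filled last, so its regiochemistry is forced. The only open question is which of the two free positions of 3 reacts first.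

## Other disconnections considered

Alternative 1: The cuts are C9–C20 and C10–O, which lead back to an abietane, the 7-oxo C20 mesylate A2, itself a few functional-group steps from carnosic acid A3. In the forward direction, ionisation of the neopentyl C20–O bond of A2 would be assisted by the arene: C9 would shift from C10 to C20, ring B would grow from six to seven atoms, and the tertiary C10 cation would be caught by a hydroxyl of the hydrated C7 ketone to give the bridged hemiketal A1.
- In favour: all carbons, ring A and the C5 stereocenter come from the chiral pool, no enantioselective step is needed, and ring expansion and bridge formation occur in one operation.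
- Against: the route depends on the supply of A3 and on telling its two phenols apart. The C10 cation can lose a proton (towards C1, C5 or C20) instead of being trapped. A1 lacks the C14 oxygen, so debenzylation and a phenol-to-quinone oxidation must follow.
- Comparison: on structure the fit is excellent, and the alternative is better in the security of the absolute configuration. On mechanism, a stepwise cationic rearrangement is less predictable than a concerted [3,3] shift. On step economy the alternative should be shorter from A3 than the chosen plan is from 1 and 6, which is a point in its favour. The chosen plan does not depend on a natural product and allows changes in ring A and in the arene.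

Alternative 2: Three bonds are cut at once, C10–O, C10–C5 and C6–C7, giving the acyclic diazo ketone A5, whose arene carries the C7 methyl ester and the C20 ketone. Forward, Rh2(S-PTTL)4 would turn the diazo carbon C10 into a carbenoid, the ester carbonyl oxygen would add to it to give a six-membered carbonyl ylide, and this dipole would add across the tethered vinyl group to give A4, closing ring A, ring B and the oxa bridge together.
- In favour: the largest gain in complexity per step of all options, an achiral open-chain precursor, relative configuration fixed by the tether, and direct formation of the methyl ketal.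
- Against: the absolute configuration depends on the chiral dirhodium complex staying associated with the ylide during the cycloaddition. The dipolarophile is an unactivated vinyl group on a quaternary carbon. The diazo group has to be installed beside a hindered aryl ketone. A4 carries a C20 carbonyl that must be removed.
- Comparison: structurally A4 differs from 16 only in the oxidation level of C20, so the endgames coincide after deoxygenation (equal). In bond-forming economy the alternative is better (three bonds and two rings in one step against one bond and one ring). In stereocontrol the chosen plan is safer, since a reagent-controlled ketone reduction followed by a stereospecific sigmatropic shift is more predictable than face selection by a catalyst-associated dipole. The overall step counts are expected to be similar.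

Alternative 3: The two aryl–carbon bonds of ring B, C9–C20 and C8–C7, are cut. This separates the arene, as the silyl triflate A8, from the bicyclic β-keto ester A7, which already holds ring A, C5 and the C1=C10 alkene. Forward, CsF would release the aryne from A8, the enolate carbon C20 of A7 would add to C9 (the aryne carbon remote from the C14 methoxy group), the aryl anion at C8 would add to the C7 ketone, and fragmentation of the resulting four-membered alkoxide would insert the two aryl carbons into the C20–C7 bond to give A6.
- In favour: a late, convergent union of two fragments; regiochemistry steered by the C14 methoxy group; A6 is a close analogue of 14, so the same iodoketalisation endgame would apply.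
- Against: A6 carries an ester on C20 that must be removed, and it lacks the C11 oxygen, which would have to be introduced by a late arene oxidation. The enolate of A7 is an extended one, so arylation at C1 or on oxygen can compete. A7 needs its own enantioselective synthesis with the stereocenter beside the gem-dimethyl carbon, which only relocates the central problem. A8 needs several steps.
- Comparison: on structure both plans reach the same ring B ketone with the C1=C10 alkene (equal), and the alternative is better in convergence. On mechanism, an anionic addition–fragmentation with several branching points stands against a unimolecular pericyclic step. On step economy the alternative is expected to be longer, given decarboxylation, C11 oxygenation and the separate syntheses of A7 and A8.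

Key step: step 11

Assumption 1: electrophilic bromination of 3 is taken to occur at C8, the free position para to the C12 methoxy group and ortho to the C14 methoxy group, as in 1 itself.
Assumption 2: 17 is drawn as the closed hemiketal; it may equilibrate with the open 10-hydroxy-7-ketone, which does not affect the last operation.
Remark on the precursor: 13 itself is kept unchanged; its preparation is redesigned so that C7 is carried as an aryl bromide, the lactone is closed at the acyl carbon, and the enol ether is made and handled without acid.

## Route

Step 1
Reactants: 1 1,2,4-trimethoxybenzene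
Product: 2 2-(2,3,6-trimethoxyphenyl)propan-2-ol
Conditions: n-BuLi, THF, 0 °C → rt; acetone, −78 °C → rt; H2O
Reagents that add atoms: acetone, CC(C)=O
Why: Directed ortho-lithiation: the C–H flanked by two methoxy groups (future C13) is the most acidic and best chelated site of 1, and the aryllithium adds to acetone (1,2-addition) to give the tertiary carbinol.

Step 2
Reactants: 2 2-(2,3,6-trimethoxyphenyl)propan-2-ol
Product: 3 1,2,4-trimethoxy-3-(propan-2-yl)benzene
Conditions: Et3SiH, CF3CO2H, CH2Cl2, 0 °C → rt
Reagents that add atoms: none
Why: Ionic hydrogenation: the acid ionises the tertiary benzylic alcohol and Et3SiH transfers hydride to the cation (or to its isopropenyl tautomer after reprotonation); aryl methyl ethers are inert.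

Step 3
Reactants: 3 1,2,4-trimethoxy-3-(propan-2-yl)benzene
Product: 4 1-bromo-2,4,5-trimethoxy-3-(propan-2-yl)benzene
Conditions: NBS, MeCN, 0 °C → rt
Reagents that add atoms: N-bromosuccinimide, O=C1CCC(=O)N1Br
Why: Electrophilic aromatic bromination; of the two free positions, C8 (para to the C12 methoxy, ortho to the C14 methoxy) should be more activated than C9, which has only one ortho-methoxy and a para-alkyl group. The bromine is the latent C7 carboxyl.

Step 4
Reactants: 4 1-bromo-2,4,5-trimethoxy-3-(propan-2-yl)benzene
Product: 5 1-bromo-2-(chloromethyl)-3,4,6-trimethoxy-5-(propan-2-yl)benzene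
Conditions: ClCH2OMe, ZnCl2 (cat.), CH2Cl2, 0 °C → rt
Reagents that add atoms: chloromethyl methyl ether, COCCl
Why: Blanc-type chloromethylation (electrophilic aromatic substitution by the methoxymethyl cation, then benzylic exchange of methoxy for chloride); only one ring position (C9) is left, so regiochemistry is forced, and it is activated by the ortho C11 methoxy and the para isopropyl group.

Step 5
Reactants: 6 4,4-dimethylcyclohex-2-en-1-one
Product: 7 2-iodo-4,4-dimethylcyclohex-2-en-1-one
Conditions: I2, pyridine, CH2Cl2, 0 °C → rt
Reagents that add atoms: iodine, II
Why: α-Iodination of an enone by a Baylis–Hillman-type sequence: conjugate addition of pyridine, iodination of the enolate, elimination of pyridine; C4 is quaternary, so no γ-deprotonation competes.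

Step 6
Reactants: 5 1-bromo-2-(chloromethyl)-3,4,6-trimethoxy-5-(propan-2-yl)benzene; 7 2-iodo-4,4-dimethylcyclohex-2-en-1-one
Product: 9 2-{[2-bromo-3,5,6-trimethoxy-4-(propan-2-yl)phenyl]methyl}-4,4-dimethylcyclohex-2-en-1-one, via arylmethylzinc chloride 8 (not isolated)
Conditions: Zn, LiCl, THF, 25 °C; then 7, Pd(dba)2 (2 mol%), P(2-furyl)3 (4 mol%), 25 °C
Reagents that add atoms: none
Why: Zinc inserts into the benzylic C–Cl bond and not into the hindered aryl C–Br bond; the Negishi coupling then forms C20–C10, since zerovalent palladium adds to the vinyl C–I bond of 7 far faster than to a di-ortho-substituted electron-rich aryl bromide.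

Step 7
Reactants: 9 2-{[2-bromo-3,5,6-trimethoxy-4-(propan-2-yl)phenyl]methyl}-4,4-dimethylcyclohex-2-en-1-one
Product: 10 (1R)-2-{[2-bromo-3,5,6-trimethoxy-4-(propan-2-yl)phenyl]methyl}-4,4-dimethylcyclohex-2-en-1-ol
Conditions: (S)-Me-CBS (C18H20BNO, 20 mol%), BH3·SMe2, THF, −20 °C; MeOH
Reagents that add atoms: none
Why: Corey–Bakshi–Shibata reduction: the 2-substituted alkene arm acts as the large group and the ring CH2 as the small one, so the (S)-oxazaborolidine should deliver hydride to the face that gives the (1R)-carbinol (the same sense as acetophenone to (R)-1-phenylethanol). An α-substituted enone is reduced 1,2, and this step sets the only reagent-controlled stereocenter of the route.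

Step 8
Reactants: 10 (1R)-2-{[2-bromo-3,5,6-trimethoxy-4-(propan-2-yl)phenyl]methyl}-4,4-dimethylcyclohex-2-en-1-ol
Product: 11 2-{[(6R)-6-hydroxy-3,3-dimethylcyclohex-1-en-1-yl]methyl}-3,4,6-trimethoxy-5-(propan-2-yl)benzoic acid
Conditions: t-BuLi (3.2 equiv), THF, −78 °C; CO2; 1 M HCl
Reagents that add atoms: carbon dioxide, O=C=O
Why: The first equivalent of t-BuLi forms the lithium alkoxide, the next two effect bromine–lithium exchange (the second consumes t-BuBr), and carboxylation of the aryllithium installs C7. At −78 °C the exchange is faster than deprotonation of the C20 methylene, and C1 is not involved.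

Step 9
Reactants: 11 2-{[(6R)-6-hydroxy-3,3-dimethylcyclohex-1-en-1-yl]methyl}-3,4,6-trimethoxy-5-(propan-2-yl)benzoic acid
Product: 12 (4aR)-7,9,10-trimethoxy-2,2-dimethyl-8-(propan-2-yl)-2,3,4,4a-tetrahydrodibenzo[b,e]oxepin-6(11H)-one (seven-membered lactone C7(=O)–O–C1–C10–C20–C9–C8, C5=C10 alkene)
Conditions: 2-chloro-1-methylpyridinium iodide, Et3N, CH2Cl2 (high dilution), 40 °C
Reagents that add atoms: none
Why: Mukaiyama lactonisation: the carboxylate is activated as a 2-acyloxypyridinium salt and the C1 hydroxyl attacks the acyl carbon, so the C1–O bond is never broken and the (R) configuration is retained. The rigid arene–CH2–alkene tether favours seven-ring closure.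

Step 10
Reactants: 12 (4aR)-7,9,10-trimethoxy-2,2-dimethyl-8-(propan-2-yl)-2,3,4,4a-tetrahydrodibenzo[b,e]oxepin-6(11H)-one
Product: 13 (4aR)-7,9,10-trimethoxy-2,2-dimethyl-6-methylidene-8-(propan-2-yl)-2,3,4,4a,6,11-hexahydrodibenzo[b,e]oxepine (exocyclic methylene C6 on C7, oxygen on C1, C5=C10 alkene)
Conditions: Cp2TiMe2 (3 equiv), PhMe–THF, 70 °C, dark; filtration through basic Al2O3
Reagents that add atoms: dimethyltitanocene, C[Ti](C)(C1C=CC=C1)C1C=CC=C1
Why: Petasis methylenation: on heating, Cp2TiMe2 loses methane to give Cp2Ti=CH2, which adds [2+2] to the lactone carbonyl and cycloreverts to the enol ether and Cp2Ti=O. The reagent is neither acidic nor Lewis acidic, so the acid-labile α-aryl enol ether and C1 survive, and the exocyclic double bond cannot move into the ring because C8 is aromatic.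

Step 11
Reactants: 13 (4aR)-7,9,10-trimethoxy-2,2-dimethyl-6-methylidene-8-(propan-2-yl)-2,3,4,4a,6,11-hexahydrodibenzo[b,e]oxepine
Product: 14 (5S)-11,12,14-trimethoxy-9(10→20)-abeo-abieta-1(10),8,11,13-tetraen-7-one (tricyclic C7 ketone, C1=C10 alkene)
Conditions: o-xylene, i-Pr2NEt (5 mol%), sealed tube, 150 °C
Reagents that add atoms: none
Why: Aliphatic Claisen rearrangement: a concerted, suprafacial [3,3] shift of the array C6=C7–O–C1–C10=C5 forms C5–C6 and breaks O–C1, driven by formation of the C7 carbonyl. The closest known reaction type is the methylenation–Claisen sequence that converts allylic lactones into carbocyclic ketones; here the allyl double bond is exocyclic to the oxacycle, so the ring size is kept and the seven-membered oxacycle is transposed into ring B. Ring B closes through a boat-shaped, bicyclo[3.2.2]-type transition state, because the benzo tether (C8, C9, C20) joins C7 to C10, the 2- and 5-positions of the six-atom array; a chair is excluded, and a three-atom tether should span the boat without unusual strain. The new stereocenter C5 is controlled by C1: the vinyl ether is held on the face of ring A that carries the C1 oxygen, so C6 bonds to C5 on that face and (1R) becomes (5S). The step needs periselectivity for the [3,3] path over heterolysis of the allylic C1–O bond, which would give 1,3-shift products, dienes and racemisation; this is secured by the absence of Lewis acids (titanium residues are removed in step 10), a trace of amine base and a non-polar solvent. Regiochemistry is not in question, since the array contains only one 1,5-diene and C7 has no enolisable neighbour. The hindered C5–C6 bond beside the gem-dimethyl carbon is formed intramolecularly, so the steric cost should appear as a higher temperature and not as a loss of selectivity.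

Step 12
Reactants: 14 (5S)-11,12,14-trimethoxy-9(10→20)-abeo-abieta-1(10),8,11,13-tetraen-7-one
Product: 15 (1S,5S,7S,10S)-7,10-epoxy-1-iodo-7,11,12,14-tetramethoxy-9(10→20)-abeo-abieta-8,11,13-triene (iodine on C1 anti to the C10 oxygen)
Conditions: NIS, MeOH (10 equiv), NaHCO3, CH2Cl2, −20 → 0 °C, dark
Reagents that add atoms: N-iodosuccinimide, O=C1CCC(=O)N1I; methanol, CO
Why: Iodo-ketalisation of a γ,δ-unsaturated ketone (5-exo, Markovnikov): the iodonium ion forms on the open α face of C1=C10, the C7 oxygen (as the carbonyl or as its methanol hemiketal) attacks the tertiary C10 from the β face anti to iodine, and methanol completes the ketal. C10 is set by the tether, since the oxygen can only reach the face of ring A that carries C6 (cis-fused tetrahydrofuran), and C7, a bridgehead, follows necessarily. The hexasubstituted arene cannot be iodinated.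

Step 13
Reactants: 15 (1S,5S,7S,10S)-7,10-epoxy-1-iodo-7,11,12,14-tetramethoxy-9(10→20)-abeo-abieta-8,11,13-triene
Product: 16 (5S,7S,10S)-7,10-epoxy-7,11,12,14-tetramethoxy-9(10→20)-abeo-abieta-8,11,13-triene
Conditions: Bu3SnH, AIBN (cat.), PhMe, 80 °C
Reagents that add atoms: none
Why: Radical chain dehalogenation: the stannyl radical abstracts iodine and the secondary C1 radical takes hydrogen from Bu3SnH. Ketal, arene and the stereocenters C5, C7 and C10 are untouched.

Step 14
Reactants: 16 (5S,7S,10S)-7,10-epoxy-7,11,12,14-tetramethoxy-9(10→20)-abeo-abieta-8,11,13-triene
Product: 18 komaroviquinone, via trimethoxyarene hemiketal 17 (not isolated)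
Conditions: 0.5 M H2SO4, MeCN, 25 °C; then (NH4)2Ce(NO3)6, MeCN–H2O, 0 °C
Reagents that add atoms: water, O
Why: Acid-catalysed ketal hydrolysis (opening of the C7–O bridge bond to an aryl- and methoxy-stabilised oxocarbenium ion, addition of water, loss of methanol, re-closure by the C10 hydroxyl), followed in the same flask by oxidative demethylation with tetravalent cerium. Water attacks the arene radical cation at C11 and C14, the para pair of methoxy groups leaves as methanol and the C12 methoxy group stays. The electron-poor quinone then holds C7 in the bridged hemiketal form, whose configuration is fixed by C5 and C10.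

## Compound list

1 | 1,2,4-trimethoxybenzene | COc1ccc(OC)c(OC)c1 | starting material
2 | 2-(2,3,6-trimethoxyphenyl)propan-2-ol | COc1ccc(OC)c(OC)c1C(C)(C)O | intermediate
3 | 1,2,4-trimethoxy-3-(propan-2-yl)benzene | COc1ccc(OC)c(OC)c1C(C)C | intermediate
4 | 1-bromo-2,4,5-trimethoxy-3-(propan-2-yl)benzene | COc1c(Br)cc(OC)c(OC)c1C(C)C | intermediate
5 | 1-bromo-2-(chloromethyl)-3,4,6-trimethoxy-5-(propan-2-yl)benzene | COc1c(Br)c(CCl)c(OC)c(OC)c1C(C)C | intermediate
6 | 4,4-dimethylcyclohex-2-en-1-one | CC1(C)CCC(=O)C=C1 | starting material
7 | 2-iodo-4,4-dimethylcyclohex-2-en-1-one | CC1(C)CCC(=O)C(I)=C1 | intermediate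
8 | {[2-bromo-3,5,6-trimethoxy-4-(propan-2-yl)phenyl]methyl}zinc chloride | COc1c(Br)c(C[Zn]Cl)c(OC)c(OC)c1C(C)C | intermediate
9 | 2-{[2-bromo-3,5,6-trimethoxy-4-(propan-2-yl)phenyl]methyl}-4,4-dimethylcyclohex-2-en-1-one | COc1c(Br)c(CC2=CC(C)(C)CCC2=O)c(OC)c(OC)c1C(C)C | intermediate
10 | (1R)-2-{[2-bromo-3,5,6-trimethoxy-4-(propan-2-yl)phenyl]methyl}-4,4-dimethylcyclohex-2-en-1-ol | COc1c(Br)c(CC2=CC(C)(C)CC[C@H]2O)c(OC)c(OC)c1C(C)C | intermediate
11 | 2-{[(6R)-6-hydroxy-3,3-dimethylcyclohex-1-en-1-yl]methyl}-3,4,6-trimethoxy-5-(propan-2-yl)benzoic acid | COc1c(C(=O)O)c(CC2=CC(C)(C)CC[C@H]2O)c(OC)c(OC)c1C(C)C | intermediate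
12 | (4aR)-7,9,10-trimethoxy-2,2-dimethyl-8-(propan-2-yl)-2,3,4,4a-tetrahydrodibenzo[b,e]oxepin-6(11H)-one | O=C1O[C@@H]2CCC(C)(C)C=C2Cc2c(OC)c(OC)c(C(C)C)c(OC)c12 | intermediate
13 | (4aR)-7,9,10-trimethoxy-2,2-dimethyl-6-methylidene-8-(propan-2-yl)-2,3,4,4a,6,11-hexahydrodibenzo[b,e]oxepine | C=C1O[C@@H]2CCC(C)(C)C=C2Cc2c(OC)c(OC)c(C(C)C)c(OC)c12 | intermediate
14 | (5S)-11,12,14-trimethoxy-9(10→20)-abeo-abieta-1(10),8,11,13-tetraen-7-one | O=C1C[C@H]2C(C)(C)CCC=C2Cc2c(OC)c(OC)c(C(C)C)c(OC)c12 | intermediate
15 | (1S,5S,7S,10S)-7,10-epoxy-1-iodo-7,11,12,14-tetramethoxy-9(10→20)-abeo-abieta-8,11,13-triene | COc1c(C(C)C)c(OC)c2c(C[C@@]34[C@@H](I)CCC(C)(C)[C@@H]3C[C@]2(OC)O4)c1OC | intermediate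
16 | (5S,7S,10S)-7,10-epoxy-7,11,12,14-tetramethoxy-9(10→20)-abeo-abieta-8,11,13-triene | COc1c(C(C)C)c(OC)c2c(C[C@@]34CCCC(C)(C)[C@@H]3C[C@]2(OC)O4)c1OC | intermediate
17 | (5S,7S,10S)-7,10-epoxy-11,12,14-trimethoxy-9(10→20)-abeo-abieta-8,11,13-trien-7-ol | COc1c(C(C)C)c(OC)c2c(C[C@@]34CCCC(C)(C)[C@@H]3C[C@]2(O)O4)c1OC | intermediate
18 | komaroviquinone, (5S,7S,10S)-7,10-epoxy-7-hydroxy-12-methoxy-9(10→20)-abeo-abieta-8,12-diene-11,14-dione | COC1=C(C(C)C)C(=O)C2=C(C[C@@]34CCCC(C)(C)[C@@H]3C[C@]2(O)O4)C1=O | target

## Step count and least certain steps

Total step count: 14. Longest linear sequence: 13 steps (steps 1–4 and 6–14, from 1); step 5 is the one-step branch from 6.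

Step 11 (key step). The boat-shaped bicyclic transition state, with bond formation beside the gem-dimethyl carbon, may need temperatures at which heterolysis of the allylic C1–O bond (1,3-shift products, dienes, loss of the stereochemical information) or adventitious hydrolysis of the enol ether overtakes the concerted shift. The fallback sets out from 10 and moves the chirality transfer into an open-chain Claisen variant. Eschenmoser–Claisen rearrangement of 10 with N,N-dimethylacetamide dimethyl acetal (xylene, 140 °C) should give 2-[(1S)-2-{[2-bromo-3,5,6-trimethoxy-4-(propan-2-yl)phenyl]methyl}-6,6-dimethylcyclohex-2-en-1-yl]-N,N-dimethylacetamide F1 with the same suprafacial C1-to-C5 transfer. A Parham cyclisation (t-BuLi, THF, −78 °C: bromine–lithium exchange, then attack of the aryllithium on the amide carbonyl) should then close ring B at C7–C8 and rejoin the route at 14. This detour is shorter than steps 8–11, but it gives up the ring transposition and relies on a seven-membered anionic ring closure.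

Step 12. The iodonium ion may be intercepted by external methanol, or the alkene may not react, because closure by the C7 oxygen has to pass through a strained bridgehead oxocarbenium ion or through a sparsely populated hemiketal. The fallback runs from 14 to 17 by oxygen delivery from a C7 hydroxyl. NaBH4 reduction of the ketone should give (5S)-11,12,14-trimethoxy-9(10→20)-abeo-abieta-1(10),8,11,13-tetraen-7-ol F2 (C7 epimers). Hydroxyl-directed epoxidation with VO(acac)2 and t-BuOOH should deliver oxygen to the face of C1=C10 over which ring B lies and give the (1R,5S,10S)-1,10-epoxide F3. LiAlH4 should open the epoxide at the secondary C1 to the (5S,10S)-7,10-diol F4. Dess–Martin oxidation of the secondary alcohol then gives the 10-hydroxy-7-ketone, that is 17, and the (NH4)2Ce(NO3)6 oxidation of step 14 completes the synthesis.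

Step 3. Substitution may occur at the other free position (C9) or at both, because the C12 methoxy group is twisted out of conjugation by its two neighbours and directs less strongly than in 1. If C9 proves the more reactive site, the two electrophiles are interchanged. Chloromethylation of 3 under the conditions of step 4 would then give 1-(chloromethyl)-2,3,5-trimethoxy-4-(propan-2-yl)benzene F5, whose only free position is C8, and bromination with N-bromosuccinimide returns to the route at 5.

Step 4. Substitution at a position flanked by bromine and methoxy may be sluggish, and the product benzyl chloride may alkylate unreacted 4 (diarylmethane formation). The fallback sets out from 4 and builds the CH2Cl group in stages. Rieche formylation (Cl2CHOMe, TiCl4, CH2Cl2, 0 °C) should give 2-bromo-3,5,6-trimethoxy-4-(propan-2-yl)benzaldehyde F6, and NaBH4 reduces it to [2-bromo-3,5,6-trimethoxy-4-(propan-2-yl)phenyl]methanol F7. SOCl2 then returns to the route at 5.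

Step 8. The aryllithium may be protonated (by the doubly activated C20 methylene or by solvent) before carbon dioxide is added, which would remove bromine without carboxylation. The fallback goes from 10 directly to 12 by palladium-catalysed carbonylative lactonisation (Pd(OAc)2, Xantphos, CO 1 atm, Et3N, PhMe, 100 °C). Oxidative addition of zerovalent palladium into the C8–Br bond, CO insertion and intramolecular alcoholysis of the acylpalladium species would form C7–C8 and C7–O in one step, bypassing 11 and step 9 without any new compound.

## Further compounds

F1 | step 11 | 2-[(1S)-2-{[2-bromo-3,5,6-trimethoxy-4-(propan-2-yl)phenyl]methyl}-6,6-dimethylcyclohex-2-en-1-yl]-N,N-dimethylacetamide | CN(C)C(=O)C[C@H]1C(C)(C)CCC=C1Cc1c(Br)c(OC)c(C(C)C)c(OC)c1OC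
F2 | step 12 | (5S)-11,12,14-trimethoxy-9(10→20)-abeo-abieta-1(10),8,11,13-tetraen-7-ol (C7 epimers) | OC1C[C@H]2C(C)(C)CCC=C2Cc2c(OC)c(OC)c(C(C)C)c(OC)c12
F3 | step 12 | (1R,5S,10S)-1,10-epoxy-11,12,14-trimethoxy-9(10→20)-abeo-abieta-8,11,13-trien-7-ol (epoxide oxygen cis to C6; C7 epimers) | OC1C[C@H]2C(C)(C)CC[C@H]3O[C@@]23Cc2c(OC)c(OC)c(C(C)C)c(OC)c12
F4 | step 12 | (5S,10S)-11,12,14-trimethoxy-9(10→20)-abeo-abieta-8,11,13-triene-7,10-diol (C7 epimers) | OC1C[C@H]2C(C)(C)CCC[C@]2(O)Cc2c(OC)c(OC)c(C(C)C)c(OC)c12
F5 | step 3 | 1-(chloromethyl)-2,3,5-trimethoxy-4-(propan-2-yl)benzene | COc1cc(CCl)c(OC)c(OC)c1C(C)C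
F6 | step 4 | 2-bromo-3,5,6-trimethoxy-4-(propan-2-yl)benzaldehyde | COc1c(Br)c(C=O)c(OC)c(OC)c1C(C)C
F7 | step 4 | [2-bromo-3,5,6-trimethoxy-4-(propan-2-yl)phenyl]methanol | COc1c(Br)c(CO)c(OC)c(OC)c1C(C)C
F0 | step 8 | none | none
A1 | alternative 1 | (5S,7S,10S)-11-benzyloxy-7,10-epoxy-12-methoxy-9(10→20)-abeo-abieta-8,11,13-trien-7-ol | COc1c(C(C)C)cc2c(C[C@@]34CCCC(C)(C)[C@@H]3C[C@]2(O)O4)c1OCc1ccccc1
A2 | alternative 1 | 11-benzyloxy-12-methoxy-7-oxoabieta-8,11,13-trien-20-yl methanesulfonate | COc1c(C(C)C)cc2c(c1OCc1ccccc1)[C@@]1(COS(C)(=O)=O)CCCC(C)(C)[C@@H]1CC2=O
A3 | alternative 1 | carnosic acid | CC(C)c1cc2c(c(O)c1O)[C@@]1(C(=O)O)CCCC(C)(C)[C@@H]1CC2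
A4 | alternative 2 | (5S,7S,10R)-7,10-epoxy-7,11,12,14-tetramethoxy-9(10→20)-abeo-abieta-8,11,13-trien-20-one | COc1c(C(C)C)c(OC)c2c(C(=O)[C@@]34CCCC(C)(C)[C@@H]3C[C@]2(OC)O4)c1OC
A5 | alternative 2 | methyl 2-(2-diazo-6,6-dimethyloct-7-enoyl)-3,4,6-trimethoxy-5-(propan-2-yl)benzoate | COC(=O)c1c(OC)c(C(C)C)c(OC)c(OC)c1C(=O)C(=[N+]=[N-])CCCC(C)(C)C=C
A6 | alternative 3 | methyl (5S)-12,14-dimethoxy-7-oxo-9(10→20)-abeo-abieta-1(10),8,11,13-tetraene-20-carboxylate | COC(=O)C1c2cc(OC)c(C(C)C)c(OC)c2C(=O)C[C@H]2C(C)(C)CCC=C12
A7 | alternative 3 | methyl (3aS)-4,4-dimethyl-2-oxo-2,3,3a,4,5,6-hexahydro-1H-indene-1-carboxylate | COC(=O)C1C(=O)C[C@H]2C(C)(C)CCC=C12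
A8 | alternative 3 | 2,4-dimethoxy-3-(propan-2-yl)-6-(trimethylsilyl)phenyl trifluoromethanesulfonate | COc1cc([Si](C)(C)C)c(OS(=O)(=O)C(F)(F)F)c(OC)c1C(C)C
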